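The earlier runs and the new flask stem from a simulated flask for substances that don't exist; the scatter is artificial.

1. Between the two earlier runs, the reagent stayed at 0.058 M and the free catalyst at 0.50 mM. The substrate rose from 0.081 M to 0.13 M, a factor of 1.60.

in all of them: free catalyst 0.50 mM

|  | substrate | reagent | remark |
|---|---|---|---|
| south | 0.081 M | 0.058 M | run made earlier |
| north-west | 0.13 M | 0.058 M | run made earlier |
| flask | 0.058 M | 0.0580 M |  |

- south (time / min: product / %): 2.00: 1; 6.00: 10; 10.0: 17; 15.0: 23; 25.0: 36; 30.0: 40
- north-west (time / min: product / %): 5.00: 4; 10.0: 9; 15.0: 14; 20.0: 17; 25.0: 19; 30.0: 23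

(readings scatter by 1.5 percentage points)

- what was read earlier has a scatter of 1.5 percentage points, one standard deviation
- what may be going on: substrate + free catalyst -> catalyst intermediate A; catalyst intermediate A -> catalyst intermediate B; reagent + catalyst intermediate B -> catalyst intermediate C; catalyst intermediate C -> catalyst intermediate D; catalyst intermediate D -> free catalyst + product; 2 reagent -> homo dimer
- no earlier run changes the charge of free catalyst; that part of a forecast is a guess
- no earlier run changes the charge of reagent; that part of a forecast is a guess

- apparent order in free catalyst when 30 % of the substrate are converted (percent change of the rate of making product for one percent more free catalyst charged)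
- apparent order in reagent when 30 % of the substrate are converted (percent change of the rate of making product for one percent more reagent charged)
- factor on the rate of making product when 30 % of the substrate are converted if free catalyst is charged twice over

2. Percent readings hide what these runs share, so I turned them into concentrations. The south run held 23 % product at 15.0 min, a mean of 1.24 mM min⁻¹.

3. The north-west run held 14 % at 15.0 min, a mean of 1.21 mM min⁻¹.

4. These two ways differ by a factor of 1.02, far less than the substrate factor. So I trusted their mean, 1.23 mM min⁻¹, and called it w, the c(product) made per minute over the first 15.0 min at these reagent and catalyst charges.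

5. But w is no steady rate. From 15.0 min to 30.0 min, the two runs averaged 0.849 mM min⁻¹, which is slower.

6. I carried w to the flask, which has the same reagent and catalyst charges but less substrate, 0.058 M. I expected 30 % conversion at 14.2 min, 31.8 % product at 15.0 min, and a rate at that conversion between 0.849 mM min⁻¹ and 1.23 mM min⁻¹. The runs gave me no measured order in reagent or catalyst.

7. The forecast gave 1.05 in free catalyst, 0.9 in reagent and a factor of 2.1 on doubling the catalyst, and on the catalyst it said "Every step is first order in catalyst".

8. The flask gave 1.2 in free catalyst, 0.71 in reagent, and a factor of 2.26 on doubling the catalyst.

    substrate + free catalyst → catalyst intermediate A (k = 2700 M⁻¹ min⁻¹)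
    catalyst intermediate A → catalyst intermediate B (k = 12.0 min⁻¹)
    reagent + catalyst intermediate B → catalyst intermediate C (k = 140 M⁻¹ min⁻¹)
    catalyst intermediate C → catalyst intermediate D (k = 8.60 min⁻¹)
    catalyst intermediate D → free catalyst + product (k = 120 min⁻¹)
    2 reagent → homo dimer (k = 0.330 M⁻¹ min⁻¹)

The flask reached 30 % at 13.7 min against my 14.2 min, and held 31.4 % product at 15.0 min against my 31.8 %; its rate at that conversion was 1.02 mM min⁻¹, below w and above the later mean. The step of reagent onto catalyst intermediate B had 62 % of its turnover up to 30.0 min behind it at 15.0 min, while reagent fell from 83.0 % at 3.00 min to 41.7 %. At 30.0 min, catalyst intermediate B, the resting state, held 75.9 % of the catalyst, and reagent stood at 17.6 %. With twice the reagent, the flask took 10.6 min to that conversion, a mean rate 1.33 times w.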